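Ring A (C1–C2–C3–C4–C5–C10, kaurane numbering) is treated as a masked 2,2-disubstituted 4,4-dimethylcyclohexane-1,3-dione: the oxygenated C1 and the carboxyl-bearing C5 flank quaternary C10, and gem-dimethyl C4 sits beside C5. A consecutive Michael–Claisen [3+3] annulation of 2-methylhept-6-en-3-one with methyl acrylate forms the C3–C4 and C1–C10 bonds in one operation and delivers the whole ring with C1 and C5 as differentiated carbonyl groups. Afterwards a CBS-set C1 carbinol relays chirality to C10 and C5 through a silicon tether, and Knoevenagel lactonization, Diels–Alder reaction and palladium-mediated cyclization build the spirolactone and the bicyclo[3.2.1]octane.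

Key step: step 2

Remark: atom labels C1–C20 follow kaurane numbering (C6 carboxyl carbon, C7 lactone carbonyl, C17 methyl on C16, C20 lactone CH2); stannane 8 is taken as purchasable.

Step 1
Reactants: 1 2-methylpropanoyl chloride; 2 but-3-en-1-ylmagnesium bromide
Product: 3 2-methylhept-6-en-3-one
Conditions: Fe(acac)3 (3 mol%), THF, −78 → 0 °C
Reagents that add atoms: none
Why: Iron-catalysed acylation of a Grignard reagent by an acid chloride is faster than addition to the product ketone, so the reaction should stop at 3 (Grignard acylation).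

Step 2
Reactants: 3 2-methylhept-6-en-3-one; 4 methyl acrylate
Product: 6 2-allyl-4,4-dimethylcyclohexane-1,3-dione, via keto ester 5 (not isolated)
Conditions: t-BuOK (2.2 equiv), THF, 0 °C → rt; then 1 M HCl
Reagents that add atoms: none
Why: t-BuOK equilibrates the enolates of 3, and the more substituted (isopropyl) enolate adds to methyl acrylate to make the C3–C4 bond and the quaternary C4 (Michael addition). Proton transfer then gives the C10 enolate of keto ester 5, which attacks the ester carbonyl in a 6-exo-trig acylation (ring A closes by Claisen condensation) to make the C1–C10 bond, and loss of methoxide followed by irreversible deprotonation of the 1,3-dione drives the sequence. The closest known reaction is the consecutive Michael–Claisen synthesis of 4,4-dimethylcyclohexane-1,3-dione from 3-methylbutan-2-one and an acrylate. No stereocenter is created (C10 of 6 is enolized), so only regioselectivity is needed. It is secured thermodynamically: Michael addition at C10 followed by closure at the isopropyl carbon would give a non-enolizable 2,2-dimethyl-1,3-dione that reverts by retro-Claisen cleavage, whereas the productive path ends in the stabilized dione enolate.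

Step 3
Reactants: 6 2-allyl-4,4-dimethylcyclohexane-1,3-dione
Product: 7 2-allyl-3-isobutoxy-6,6-dimethylcyclohex-2-en-1-one
Conditions: isobutanol, p-TsOH (cat.), toluene, reflux, Dean–Stark trap
Reagents that add atoms: 2-methylpropan-1-ol, CC(C)CO
Why: Acid-catalysed O-alkylation of the enolized dione with removal of water (vinylogous ester formation) should place the alkoxy group on C1, remote from the C4 methyls, because the isomer with the alkoxy group on C5 is crowded by the gem-dimethyl group.

Step 4
Reactants: 7 2-allyl-3-isobutoxy-6,6-dimethylcyclohex-2-en-1-one; 8 tributyl[(benzyloxy)methyl]stannane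
Product: 10 2-allyl-3-[(benzyloxy)methyl]-4,4-dimethylcyclohex-2-en-1-one, via tertiary carbinol 9 (not isolated)
Conditions: 8, n-BuLi, THF, −78 °C; then 7, −78 → 0 °C; then 1 M HCl, rt
Reagents that add atoms: none
Why: Tin–lithium exchange gives BnOCH2Li, which adds 1,2 to the C5 carbonyl, and aqueous acid hydrolyses the enol ether with loss of water so that the carbonyl moves to C1 and C6 sits on C5 (Stork–Danheiser transposition).

Step 5
Reactants: 10 2-allyl-3-[(benzyloxy)methyl]-4,4-dimethylcyclohex-2-en-1-one
Product: 11 (1S)-2-allyl-3-[(benzyloxy)methyl]-4,4-dimethylcyclohex-2-en-1-ol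
Conditions: (R)-2-methyl-CBS-oxazaborolidine (10 mol%), catecholborane, toluene, −78 °C
Reagents that add atoms: none
Why: Corey–Bakshi–Shibata reduction, in which the substituted alkenyl flank (C10) acts as the large group, so the (R)-catalyst should deliver hydride to the face that gives the (1S)-allylic alcohol, the first stereocenter.

Step 6
Reactants: 11 (1S)-2-allyl-3-[(benzyloxy)methyl]-4,4-dimethylcyclohex-2-en-1-ol
Product: 12 (bromomethyl)dimethylsilyl ether of 11
Conditions: BrCH2SiMe2Cl, Et3N, DMAP (cat.), CH2Cl2, 0 °C
Reagents that add atoms: (bromomethyl)chlorodimethylsilane, C[Si](C)(Cl)CBr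
Why: Silylation of the allylic alcohol attaches the radical precursor to O1 without touching the stereocenter.

Step 7
Reactants: 12 (bromomethyl)dimethylsilyl ether of 11
Product: 14 (1S,2S,3R)-2-allyl-3-[(benzyloxy)methyl]-2-(hydroxymethyl)-4,4-dimethylcyclohexan-1-ol, via cyclic siloxane 13 (not isolated)
Conditions: Bu3SnH (slow addition), AIBN (cat.), benzene, 80 °C; then 30% H2O2, KF, KHCO3, THF/MeOH, 50 °C
Reagents that add atoms: hydrogen peroxide, OO
Why: The α-silyl radical cyclizes 5-exo-trig onto C10 on the face of O1 (silicon-tethered radical cyclization), which sets quaternary C10 with C20 cis to O1, the C5 radical then takes hydrogen from Bu3SnH axially, anti to the axial C20 and C4 methyl, which should place C6 cis to C20, and Tamao–Fleming oxidation converts the C–Si bond into C20–OH with retention.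

Step 8
Reactants: 14 (1S,2S,3R)-2-allyl-3-[(benzyloxy)methyl]-2-(hydroxymethyl)-4,4-dimethylcyclohexan-1-ol
Product: 15 (1S,2S,3R)-3-[(benzyloxy)methyl]-2-(hydroxymethyl)-4,4-dimethyl-2-[(E)-prop-1-enyl]cyclohexan-1-ol
Conditions: RuHCl(CO)(PPh3)3 (5 mol%), toluene, 80 °C
Reagents that add atoms: none
Why: The ruthenium hydride moves the terminal double bond one position to the more stable internal alkene (olefin isomerization), so that the carbon on C10 (C9) can later be cut down to an aldehyde; no stereocenter is involved.

Step 9
Reactants: 15 (1S,2S,3R)-3-[(benzyloxy)methyl]-2-(hydroxymethyl)-4,4-dimethyl-2-[(E)-prop-1-enyl]cyclohexan-1-ol; 16 2,2,6-trimethyl-4H-1,3-dioxin-4-one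
Product: 17 C20-O-acetoacetate (3-oxobutanoate of the primary hydroxyl) of 15
Conditions: 16 (1.1 equiv), toluene, 110 °C
Reagents that add atoms: none
Why: Thermolysis of 16 releases acetylketene, which should be trapped faster by the primary C20 hydroxyl than by the neopentyl secondary C1 hydroxyl (acetoacetylation), bringing in C7, C8, C15 and C16.

Step 10
Reactants: 17 C20-O-acetoacetate of 15
Product: 18 C1-O-acetate of 17
Conditions: Ac2O, pyridine, DMAP (cat.), CH2Cl2, 0 °C → rt
Reagents that add atoms: acetic anhydride, CC(=O)OC(C)=O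
Why: DMAP-catalysed esterification of the remaining secondary alcohol installs the C1 acetate of the target with retention at C1.

Step 11
Reactants: 18 C1-O-acetate of 17
Product: 20 (6S,7R,11S)-4-acetyl-7-[(benzyloxy)methyl]-8,8-dimethyl-3-oxo-2-oxaspiro[5.5]undec-4-en-11-yl acetate, via aldehyde 19 (not isolated)
Conditions: O3, CH2Cl2, −78 °C; Me2S; evaporation of volatiles; then piperidine (cat.), AcOH (cat.), 4 Å molecular sieves, CH2Cl2, rt
Reagents that add atoms: none
Why: Ozonolysis cleaves the propenyl group to the non-enolizable C9 aldehyde, which condenses with the tethered acetoacetate methylene C8 (intramolecular Knoevenagel condensation) to close the six-membered lactone and create the doubly activated C8=C9 dienophile.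

Step 12
Reactants: 20 spiro unsaturated acetyl lactone; 21 buta-1,3-diene
Product: 22 Diels–Alder adduct (cis-fused cyclohexene ring C with C12=C13, acetyl on quaternary C8, hydrogen on C9; 1S,5R,8S,9S,10S)
Conditions: 21 (excess), ZnCl2, CH2Cl2, 0 °C → rt, sealed tube
Reagents that add atoms: none
Why: Lewis-acid-promoted Diels–Alder reaction in which suprafacial addition across the ring C8=C9 bond gives the cis ring fusion and the diene should approach from the C1 side of the spiro ring, away from C5 with its benzyloxymethyl arm and the C4 methyls, which sets C8 and C9 relative to C10.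

Step 13
Reactants: 22 Diels–Alder adduct
Product: 23 tert-butyldimethylsilyl enol ether of 22 (C15(OTBS)=C16H2)
Conditions: TBSOTf, Et3N, CH2Cl2, 0 °C
Reagents that add atoms: tert-butyldimethylsilyl trifluoromethanesulfonate, CC(C)(C)[Si](C)(C)OS(=O)(=O)C(F)(F)F
Why: The methyl ketone can enolize only towards C16 because C8 is quaternary, so soft enolization should give a single silyl enol ether.

Step 14
Reactants: 23 silyl enol ether of 22
Product: 24 bicyclo[3.2.1]octenone (ring D closed by the C13–C16 bond, C11=C12 alkene, C15 ketone, C16H2; 1S,5R,8S,9S,10S,13R)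
Conditions: Pd(OAc)2 (1.1 equiv), MeCN, rt
Reagents that add atoms: none
Why: Divalent palladium activates the C12=C13 bond, C16 of the enol ether attacks C13 in the 5-exo mode (palladium-mediated oxidative cyclization of a silyl enol ether onto an alkene, the carbon analogue of the iodolactonization of cyclohex-3-enecarboxylic acids), β-hydride elimination gives the C11=C12 alkene, and the one-atom bridge C14 forces the new bond onto the face of C15, which fixes C13.

Step 15
Reactants: 24 bicyclo[3.2.1]octenone
Product: 25 16-methylene derivative of 24 (exocyclic C16=C17H2 conjugated to the C15 ketone)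
Conditions: (CH2O)n, N-methylanilinium trifluoroacetate, THF, reflux
Reagents that add atoms: formaldehyde (as paraformaldehyde), C=O
Why: Mannich-type α-methylenation at C16, the only enolizable position of the ketone, should give the exocyclic enone under mildly acidic conditions that spare the acetate, the lactone and the benzyl ether.

Step 16
Reactants: 25 16-methylene ketone
Product: 26 C6 primary alcohol of the target skeleton (1S,5R,8S,9S,10S,13R,16R)
Conditions: H2 (1 atm), Pd/C, EtOAc/EtOH, rt
Reagents that add atoms: none
Why: Heterogeneous hydrogenation should add hydrogen to the exocyclic C16=C17 bond from the open exo face (the endo face is shielded by the C11–C12 bridge), which sets C16 with the methyl group endo, and it also saturates C11=C12 and removes the benzyl group by hydrogenolysis.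

Step 17
Reactants: 26 C6 primary alcohol
Product: 27 CNP0161834.1 (target acid, 1S,5R,8S,9S,10S,13R,16R)
Conditions: TEMPO (cat.), PhI(OAc)2, MeCN/H2O, rt
Reagents that add atoms: water, O
Why: Nitroxyl-catalysed oxidation takes the primary C6 alcohol through the aldehyde hydrate to the carboxylic acid under near-neutral conditions that should leave the ketone, the acetate, the lactone and the stereocenters at C5 and C16 untouched.

Compound list
1 | 2-methylpropanoyl chloride | CC(C)C(Cl)=O | starting material
2 | but-3-en-1-ylmagnesium bromide | C=CCC[Mg]Br | starting material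
3 | 2-methylhept-6-en-3-one | CC(C)C(=O)CCC=C | intermediate
4 | methyl acrylate | COC(=O)C=C | starting material
5 | methyl 4,4-dimethyl-5-oxonon-8-enoate | COC(=O)CCC(C)(C)C(=O)CCC=C | intermediate
6 | 2-allyl-4,4-dimethylcyclohexane-1,3-dione | O=C1CCC(C)(C)C(=O)C1CC=C | intermediate
7 | 2-allyl-3-isobutoxy-6,6-dimethylcyclohex-2-en-1-one | CC(C)COC1=C(CC=C)C(=O)C(C)(C)CC1 | intermediate
8 | tributyl[(benzyloxy)methyl]stannane | CCCC[Sn](CCCC)(CCCC)COCc1ccccc1 | starting material
9 | 2-allyl-1-[(benzyloxy)methyl]-3-isobutoxy-6,6-dimethylcyclohex-2-en-1-ol (racemic) | CC(C)COC1=C(CC=C)C(O)(COCc2ccccc2)C(C)(C)CC1 | intermediate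
10 | 2-allyl-3-[(benzyloxy)methyl]-4,4-dimethylcyclohex-2-en-1-one | O=C1CCC(C)(C)C(COCc2ccccc2)=C1CC=C | intermediate
11 | (1S)-2-allyl-3-[(benzyloxy)methyl]-4,4-dimethylcyclohex-2-en-1-ol | O[C@H]1CCC(C)(C)C(COCc2ccccc2)=C1CC=C | intermediate
12 | (bromomethyl)dimethylsilyl ether of 11 | BrC[Si](C)(C)O[C@H]1CCC(C)(C)C(COCc2ccccc2)=C1CC=C | intermediate
13 | cis-fused cyclic siloxane (O1–SiMe2–C20H2 bridge from C1 to C10, allyl on C10, benzyloxymethyl on C5 cis to C20) | C[Si]1(C)O[C@H]2CCC(C)(C)[C@@H](COCc3ccccc3)[C@@]2(CC=C)C1 | intermediate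
14 | (1S,2S,3R)-2-allyl-3-[(benzyloxy)methyl]-2-(hydroxymethyl)-4,4-dimethylcyclohexan-1-ol | O[C@H]1CCC(C)(C)[C@@H](COCc2ccccc2)[C@@]1(CC=C)CO | intermediate
15 | (1S,2S,3R)-3-[(benzyloxy)methyl]-2-(hydroxymethyl)-4,4-dimethyl-2-[(E)-prop-1-enyl]cyclohexan-1-ol | O[C@H]1CCC(C)(C)[C@@H](COCc2ccccc2)[C@@]1(/C=C/C)CO | intermediate
16 | 2,2,6-trimethyl-4H-1,3-dioxin-4-one | CC1=CC(=O)OC(C)(C)O1 | starting material
17 | C20-O-acetoacetate of 15 (C1 S, C5 R, C10 S) | O[C@H]1CCC(C)(C)[C@@H](COCc2ccccc2)[C@@]1(/C=C/C)COC(=O)CC(C)=O | intermediate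
18 | C1-O-acetate of 17 (C1 S, C5 R, C10 S) | CC(=O)O[C@H]1CCC(C)(C)[C@@H](COCc2ccccc2)[C@@]1(/C=C/C)COC(=O)CC(C)=O | intermediate
19 | C10 carbaldehyde from 18 (C1 S, C5 R, C10 R) | CC(=O)O[C@H]1CCC(C)(C)[C@@H](COCc2ccccc2)[C@@]1(C=O)COC(=O)CC(C)=O | intermediate
20 | (6S,7R,11S)-4-acetyl-7-[(benzyloxy)methyl]-8,8-dimethyl-3-oxo-2-oxaspiro[5.5]undec-4-en-11-yl acetate | CC(=O)O[C@H]1CCC(C)(C)[C@@H](COCc2ccccc2)[C@@]12COC(=O)C(C(C)=O)=C2 | intermediate
21 | buta-1,3-diene | C=CC=C | starting material
22 | Diels–Alder adduct, cis-fused ring C (C12=C13), acetyl on C8 (1S,5R,8S,9S,10S) | CC(=O)O[C@H]1CCC(C)(C)[C@@H](COCc2ccccc2)[C@@]12COC(=O)[C@@]3(C(C)=O)CC=CC[C@@H]23 | intermediate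
23 | tert-butyldimethylsilyl enol ether of 22 | CC(=O)O[C@H]1CCC(C)(C)[C@@H](COCc2ccccc2)[C@@]12COC(=O)[C@@]3(C(=C)O[Si](C)(C)C(C)(C)C)CC=CC[C@@H]23 | intermediate
24 | bicyclo[3.2.1]octenone with C11=C12 and C16H2 (1S,5R,8S,9S,10S,13R) | CC(=O)O[C@H]1CCC(C)(C)[C@@H](COCc2ccccc2)[C@@]12COC(=O)[C@@]13C[C@@H](C=C[C@H]12)CC3=O | intermediate
25 | 16-methylene derivative of 24 (1S,5R,8S,9S,10S,13S) | CC(=O)O[C@H]1CCC(C)(C)[C@@H](COCc2ccccc2)[C@@]12COC(=O)[C@@]13C[C@@H](C=C[C@H]12)C(=C)C3=O | intermediate
26 | C6 primary alcohol of the target skeleton (1S,5R,8S,9S,10S,13R,16R) | CC(=O)O[C@H]1CCC(C)(C)[C@@H](CO)[C@@]12COC(=O)[C@@]13C[C@@H](CC[C@H]12)[C@@H](C)C3=O | intermediate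
27 | CNP0161834.1, target acid (1S,5R,8S,9S,10S,13R,16R) | CC(=O)O[C@H]1CCC(C)(C)[C@@H](C(=O)O)[C@@]12COC(=O)[C@@]13C[C@@H](CC[C@H]12)[C@@H](C)C3=O | target

Total step count: 17. Longest linear sequence: 17 steps (from 1 and 2 to 27).

Steps most likely to fail

Step 12 (Diels–Alder reaction). What may go wrong: poor facial selectivity, because the diene may not distinguish well enough between the C1 side (acetate) and the C5 side (benzyloxymethyl arm) of the spiro ring, or slow cycloaddition at the neopentyl carbon C9 with loss of material by diene oligomerization. The fallback sets out from 17 and comes back at 22; it delivers the diene from the C1 oxygen through a temporary silicon tether. Ozonolysis and Knoevenagel condensation of 17 under the conditions of step 11 should give the C1-hydroxy spirolactone F2. Silylation with (buta-1,3-dien-2-yl)chlorodimethylsilane (C=CC(=C)[Si](C)(C)Cl, Et3N) should give the dienylsilyl ether F3. On heating (toluene, 110 °C), a type 2 intramolecular Diels–Alder reaction can reach only the C1 face of C8=C9 and should give the bridged siloxane cycloadduct F4 with silicon on C12. TBAF should cleave the Si–O bond and protodesilylate the vinylsilane to the hydroxy adduct F5, and acetylation (Ac2O, pyridine, DMAP) then gives 22.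

Step 14 (palladium-mediated closure of ring D). What may go wrong: attack on the distal alkene carbon C12 (six-membered closure to the bicyclo[2.2.2]octane isomer), or loss of the silyl enol ether by protodesilylation before the C–C bond forms. The fallback sets out from 23 and comes back at 26; it uses a radical closure in place of the organopalladium one. NBS (THF, 0 °C) should convert 23 into the bromomethyl ketone F6. Bu3SnH and AIBN should generate the C16 radical, whose 5-exo cyclization onto C13 and hydrogen transfer to C12 give the saturated bicyclo[3.2.1]octanone F7. α-Methylenation as in step 15 gives the saturated methylene ketone F8, and hydrogenation as in step 16 gives 26.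

Step 2 (key step). What may go wrong: competing Michael addition through the less hindered C10 enolate of 3, leading to double addition and acrylate oligomers. The fallback sets out from 4 (with purchased 3-methylbutan-2-one) and comes back at 6. The same Michael–Claisen annulation on 3-methylbutan-2-one, where only the isopropyl carbon can open a productive sequence, should give 4,4-dimethylcyclohexane-1,3-dione F1. Pd(PPh3)4-catalysed C-allylation with allyl acetate (Tsuji–Trost reaction) then puts the allyl group on C10 and gives 6; the two ring bonds are still formed in one operation.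

Further compounds
F1 | step 2 | 4,4-dimethylcyclohexane-1,3-dione | CC1(C)CCC(=O)CC1=O
F2 | step 12 | C1-hydroxy spirolactone (C1–OH analogue of 20) | O[C@H]1CCC(C)(C)[C@@H](COCc2ccccc2)[C@@]12COC(=O)C(C(C)=O)=C2
F3 | step 12 | (buta-1,3-dien-2-yl)dimethylsilyl ether of F2 | C=CC(=C)[Si](C)(C)O[C@H]1CCC(C)(C)[C@@H](COCc2ccccc2)[C@@]12COC(=O)C(C(C)=O)=C2
F4 | step 12 | bridged siloxane cycloadduct (O1–SiMe2–C12, C12=C13) | C[Si]1(C)O[C@H]2CCC(C)(C)[C@@H](COCc3ccccc3)[C@@]24COC(=O)[C@@]5(C(C)=O)CC=C1C[C@@H]45
F5 | step 12 | hydroxy adduct (C1–OH analogue of 22) | O[C@H]1CCC(C)(C)[C@@H](COCc2ccccc2)[C@@]12COC(=O)[C@@]3(C(C)=O)CC=CC[C@@H]23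
F6 | step 14 | bromomethyl ketone from 23 | CC(=O)O[C@H]1CCC(C)(C)[C@@H](COCc2ccccc2)[C@@]12COC(=O)[C@@]3(C(=O)CBr)CC=CC[C@@H]23
F7 | step 14 | saturated bicyclo[3.2.1]octanone (C16H2, C11H2, C12H2) | CC(=O)O[C@H]1CCC(C)(C)[C@@H](COCc2ccccc2)[C@@]12COC(=O)[C@@]13C[C@@H](CC[C@H]12)CC3=O
F8 | step 14 | saturated methylene ketone (C16=C17H2) | CC(=O)O[C@H]1CCC(C)(C)[C@@H](COCc2ccccc2)[C@@]12COC(=O)[C@@]13C[C@@H](CC[C@H]12)C(=C)C3=O
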